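Working out how fast the gas can enter is the easy step here, so I began there, with none of the coupling partner dissolved and the transfer running at its full rate.

| setting | dusk | summer | midnight |
|---|---|---|---|
| substrate | 0.31 M | 0.31 M | 0.31 M |
| gas | 74 mM (held) | 74 mM (held) | 74 mM (held) |
| time | 15 min | 15 min | 15 min |
| remark | at 45 °C until 10 min, from then on at 20 °C |  |  |
| temperature |  | 45 °C | 20 °C |

    substrate + coupling partner → single product + by-product (k1 = 6.29 /M/min, Ea1 = 40.0 kJ/mol)
    coupling partner + single product → double product + by-product (k2 = 8.22 /M/min, Ea2 = 47.0 kJ/mol)
    coupling partner + double product → tris adduct + by-product (k3 = 5.08 /M/min, Ea3 = 64.0 kJ/mol)
    gas ⇌ coupling partner, rate k4*(csat - [coupling partner]) (k4 = 0.214 /min, csat = 74 mM)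
    (constants at 20 °C)

- at the start none of coupling partner is dissolved
- the list of constants is for 20 °C, to be carried to other temperatures by the activation energies

- the flask with the highest amount of double product, in percent of the substrate charged ("all alike" if they lie within 1.5 percentage points) (dusk / summer / midnight / all alike)
- final double product, as a percentage of the substrate charged, in dusk
- final double product, as a percentage of the substrate charged, in summer
- final double product, as a percentage of the substrate charged, in midnight

I turned each constant into a time at the charged amounts, giving each coupling its other reactant at the whole charge as a yardstick, and the transfer, which has no activation energy, the same time in both columns. My small table had these rows, the time at 20 °C standing before the time at 45 °C: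

- gas passing in: 4.67 min and 4.67 min
- first coupling, on substrate: 0.513 min and 0.141 min
- second coupling, on single product: 0.392 min and 0.0862 min
- third coupling, on double product: 0.635 min and 0.0807 min

Reading the first row against the second, I saw that dissolved partner met substrate about ten times sooner than it arrived in the cold, and sooner still in the heat. So, while much substrate stood, I took the gas passage as the rate-limiting step at both temperatures. I therefore kept one quantity, 0.0511 /min, and named it the supply ceiling: the transfer constant times the saturation concentration, divided by the charged substrate, which is the fraction of the charge that can be coupled per minute. Each coupling uses one partner and gives one by-product, so by-product over 15 min could reach at most 76.6 % of the charge, and no temperature enters that figure.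

The last two rows then told me where the heat would act. At these equal yardstick amounts, the time of the second coupling was shorter than that of the third in the cold column, while in the hot column the order turned. I expected like totals of coupling, with summer ahead in tris adduct; how much double product that left I could not reckon by hand, so I stopped there.

The forecast gave 13.8 % for dusk, 13.4 % for summer and 14.2 % for midnight, hence all alike, saying “Heat therefore adds little uptake and mainly shifts selectivity towards over-reaction to the tris adduct”.

The simulation gave 14.0 % for dusk, 13.4 % for summer and 14.0 % for midnight, so all alike.

In dusk, summer and midnight, substrate still stood at 52 %, 52 % and 52 % of the charge at 15 min while the couplings ran side by side, and by-product had reached 70.7 %, 74.1 % and 67.3 % of the charge, below the ceiling of 76.6 %. The flasks parted in tris adduct, which ended at 6.51 % in summer, 4.44 % in dusk, cooled at 10 min, and 2.89 % in midnight. The neighbour of midnight charged with 0.78 M of substrate has a ceiling of 30.5 % of its own charge, reached 28.9 % in by-product, and ended with 3.83 % double product.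

The constants are those of an exercise; the rest is arithmetic.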